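Charge over what is left: that ratio for the coupling partner is what two chemists dispute for the flask below.

the same everywhere: coupling partner 0.651 M; free catalyst 11 mM
- north-east: starting material 0.62 M; second substrate 0.62 M; impurity 7 mM; the very flask that is asked about, followed so far
- north: starting material 0.31 M; second substrate 0.62 M; impurity 7 mM; run made earlier
- flask: starting material 0.62 M; second substrate 0.620 M; impurity 7.0 mM

| run | time / h | target / % | starting material / % |
|---|---|---|---|
| north-east | 0.417 | 10.9 | 87.7 |
| north-east | 0.667 | 16.3 | 83.6 |
| north-east | 1.00 | 20.1 | 78.2 |
| north-east | 2.00 | 31.8 | 68.0 |
| north-east | 3.00 | 40.4 | 59.4 |
| north-east | 5.00 | 54.1 | 46.1 |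
| north | 0.333 | 13.9 | 84.6 |
| north | 0.500 | 19.5 | 80.7 |
| north | 0.833 | 25.5 | 73.4 |
| north | 1.33 | 36.2 | 64.2 |
| north | 2.50 | 53.2 | 46.3 |
| north | 4.00 | 70.1 | 30.1 |

(scatter of a reading: 0.5 percentage points)

- the earlier runs were read with a standard deviation of 0.5 percentage points
- on the list of suspects stand: free catalyst + impurity -> spent catalyst; coupling partner + catalyst intermediate A -> free catalyst + target; starting material + free catalyst <-> catalyst intermediate A; second substrate <-> dormant form; coupling partner + catalyst intermediate B -> free catalyst + second product; second substrate + free catalyst <-> catalyst intermediate B
- no earlier run changes the charge of coupling partner; that part of a forecast is a guess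

1. apparent order in coupling partner when 30% of the starting material are converted (percent change of the rate of making target for one percent more coupling partner charged)

On the list of suspects, one coupling partner is spent for each target made, and partner also goes to second product.

The first chemist made the forecast: 0.75, within 0.25 to 1.4. That chemist grants that more charge means more partner present, but adds: “Partial saturation and the competing second-product pathway temper this”.

The second view is my own. I take the binding of starting material to free catalyst as settled and assume that c(catalyst intermediate A) does not follow c(coupling partner). The rate is then proportional to c(coupling partner), and the order in the charge is just a matter of leverage. At 30% conversion, counting one partner per starting material converted and leaving the second-product route out of the estimate, 0.186 M of partner is gone and 0.465 M remains, so the charge-to-present ratio, the leverage 1.40, says by this estimate that one percent more charged is 1.40 percent more present. My number is higher than the forecast's. No run varies the partner, so both remain guesses.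

The simulation gives 1.5.

    free catalyst + impurity → spent catalyst (k = 41.0 M⁻¹ min⁻¹)
    coupling partner + catalyst intermediate A → free catalyst + target (k = 0.770 M⁻¹ min⁻¹)
    starting material + free catalyst ⇌ catalyst intermediate A (K = 11.0 M⁻¹, k = 16.0 M⁻¹ min⁻¹)
    second substrate ⇌ dormant form (K = 18.0, k = 0.00100 min⁻¹)
    coupling partner + catalyst intermediate B → free catalyst + second product (k = 0.640 M⁻¹ min⁻¹)
    second substrate + free catalyst ⇌ catalyst intermediate B (K = 0.950 M⁻¹, k = 0.760 M⁻¹ min⁻¹)

That is twice the forecast and close to the leverage of 1.40. The north run, with half the starting material, has by the same estimate a leverage of 1.17 at the same conversion, but no order in partner is given for that run. In the flask, impurity met free catalyst early: at 1.00 h spent catalyst stood at 58.6% of the catalyst charged, with 7.90% of the impurity left. With impurity at 0% by 5.00 h, coupling partner went on reacting with catalyst intermediate A, which then held 24.3% of the catalyst, until at 10.0 h the partner stood at 23.4% of its charge.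

The numbers in the tables are calculated from invented constants; the scatter is artificial.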